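## Structural features

Selaginellin F is built on one benzene ring (ring A) with four different carbon substituents on adjacent positions. C1 carries the methide carbon C7 of a para-quinone methide, which also holds a 4-hydroxyphenyl group. C2 carries a 2,4-dihydroxyphenyl group (ring B), C5 a hydroxymethyl group and C6 a (4-hydroxyphenyl)ethynyl unit (C8≡C9); C3 and C4 are the only CH positions. The target has no stereocentre, and the hindered rotations about the ring A–ring B bond and the C1–C7 bond are not defined in it, so the three adjacent centres created in the cycloaddition (C1, C2 and C6 of ring A) are only transient. The fragile parts are the quinone methide (electrophilic at C7, in equilibrium with the carbinol and its cation), the 2'-hydroxyl of ring B within reach of C7, the electron-rich diarylalkyne and the free resorcinol. The real difficulty is the regiocontrolled assembly of the contiguously substituted ring A with its crowded C1–C7 bond, and the release of the quinone methide only at the very end. The atoms C7, C1, C2, C1', C2' and the 2'-oxygen can be tied into a six-membered lactone, which makes C1=C2 the C3=C4 double bond of a coumarin with C7 as its carbonyl carbon. With a nitro group on C1 this bond is a strong dienophile, and C3–C6 with the oxymethyl group on C5 and the alkyne on C6 correspond to a 1-alkynyl-2-(oxymethyl)buta-1,3-diene.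

## Logic of the disconnections

22 to 20 (through 21): the exocyclic C7=C bond is turned back into a C7–OH bond and every hydroxyl is returned to an acetal or silyl ether. The quinone methide is too electrophilic to carry, and it arises from a bis(4-oxyaryl) carbinol by ionisation and proton loss. The gain is a stable triarylmethanol. The demand is that one acid treatment removes four methoxymethyl groups and one silyl group and dehydrates, without the 2'-hydroxyl closing onto C7 and without harm to the alkyne.

20 to 17 and 7: both C7–aryl bonds are cut. The two aryl groups are identical, and in 17 C7 is a lactone carbonyl that can accept two aryl anions while the ring oxygen masks the 2'-hydroxyl. Two rings are removed and a flat tricyclic lactone remains. The demand is that 18 (made from 7) adds twice, the second time to the hindered ketone 19.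

17 to 16 to 15: no skeletal bond is cut; ring A is taken back from the arene to a cyclohexadiene and then to a nitrocyclohexene by formal addition of H2 and HNO2. This exposes a cyclohexene that is a Diels–Alder retron and makes the nitro group a traceless activator. The demand is loss of HNO2 under base without damage at the propargylic position, followed by a clean dehydrogenation.

15 to 5 and 14: the bonds C2–C3 and C1–C6 of ring A are cut. This divides the molecule into two fragments of similar size, each a few steps from commercial material, and places all four ring A substituents through the choice of diene and dienophile. The demand is the orientation in which the CH2 terminus of 14 bonds to C4 of 5, an accessible s-cis diene, and enough thermal stability of both partners.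

5 to 2 and 3, and 2 to 1: the C1=C2 bond of ring A (the coumarin C3=C4 bond) and the lactone C–O bond are cut. A condensation of an aldehyde with an activated methylene compound followed by lactonisation forms both. The demand is a free 2-hydroxyl in 2, so the protection of 1 must stop at the 4-oxygen.

14 to 13 and 9: the C6–C8 bond (sp2–sp) is cut. An alkenyl iodide couples with a terminal alkyne with retention of geometry. The demand is that iodine in 13 stands trans to the vinyl group.

13 to 12 to 10: the bond between the vinyl group and the central carbon (C4–C5 of ring A) and the C–I bond are cut. Anti addition of a vinyl Grignard reagent across the triple bond of 10, with magnesium held by the alkoxide, followed by iodination gives this geometry directly.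

9 to 7 to 6: the aryl–C9 bond is cut; the two alkyne carbons come from trimethylsilylacetylene. 7 serves twice, as precursor of 9 and of 18, which keeps the number of different building blocks low.

## Other disconnections considered

Alternative 1: The cut is at C6–C8 and C1–C7, with ring A as an aryne (C1≡C6) that inserts into a C–CO bond of a symmetric diketone. In the forward step CsF would release the aryne from silyl triflate A1, and the enolate carbon of diketone A2 would add at C6. The C1 carbanion would close onto a carbonyl and the four-membered alkoxide would fragment to benzophenone A3 with an aroylmethyl arm at C6.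
- In its favour: ring A is aromatic throughout; C7 arrives as a diaryl ketone, so one aryl nucleophile suffices and no lactone is opened; C9 arrives with its aryl group; the C2 allyloxy group directs the nucleophile to the distal carbon C6.
- Against it: C6 is also ortho to the C5 side chain, so the electronically preferred attack is the sterically worse one. A1 is a pentasubstituted benzene needing a long preparation. After the key step the aroylmethyl arm must be dehydrated to the alkyne beside a second ketone, the allyl ether exchanged for a triflate, and ring B attached by cross-coupling next to the benzophenone.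
- Comparison: on structure it is the better plan for the oxidation level of C7 and for avoiding any dihydroarene; the chosen plan is better in carrying ring B and its 2'-oxygen from the start. On mechanism both depend on electronically controlled orientation (aryne distortion against frontier-orbital matching), which is about equal. On step economy the alternative should be longer.

Alternative 2: The cut is at C1–C2, C3–C4 and C5–C6, with ring A made from three tethered alkynes. In the forward step RhCl(PPh3)3 (univalent rhodium) would cyclotrimerise triyne A4 under high dilution to bis-lactone A5, closing ring A, the six-membered aryl lactone and a five-membered phthalide at once.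
- In its favour: the tethers fix the regiochemistry completely, which is better than the electronic control of the chosen plan. Ring A is formed aromatic, ring B is in place, and the step is an isomerisation with no by-product.
- Against it: A4 is a mixed diester of acetylenedicarboxylic acid with a phenol and a propargylic alcohol, a labile and strongly electrophilic substrate that is awkward to assemble. C8 arrives as a lactone carbonyl and must be reduced to the aldehyde, homologated to the terminal alkyne and arylated, with the two lactones told apart beforehand.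
- Comparison: on structure it creates more rings per step, but the phthalide is not part of the target and has to be taken apart. On mechanism the metallacycle pathway is at least as dependable as the cycloaddition and needs no oxidation of ring A, which is a point in its favour. On step economy the oxidation-level mismatch at C8 should make the route longer.

Alternative 3: The cut is at C1–C7 and C8–C9, with a later cleavage of C7–C9. In the forward step Pd(OAc)2, NaOAc and Bu4NCl in DMF would turn triflate aldehyde A6 and tolane A7 into indenone A8. The C1 arylpalladium adds across the alkyne and the alkenylpalladium closes onto the aldehyde carbon C8. Epoxidation to A9 and an Eschenmoser–Tanabe fragmentation would then give alkynyl benzophenone A10.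
- In its favour: the symmetric alkyne removes any regiochemical question. Both the C7 and the C9 aryl groups come from one simple tolane. The fragmentation unveils exactly the ortho-alkynyl benzophenone that needs one aryllithium addition, and ring B stays fully protected until the last step.
- Against it: A6 is a tetrasubstituted benzene that already needs a biaryl coupling. Oxidative addition at C1 is flanked by ring B and the formyl group. Epoxidation of a tetrasubstituted 2,3-diarylindenone and hydrazone formation at a hindered ketone are both demanding.
- Comparison: on structure it equals the chosen plan in the final acid step (the same cation with a free 2'-hydroxyl appears) and is better at C7, which needs one aryl addition and not two. On mechanism the palladium annulation on a doubly ortho-substituted triflate is less secure than a thermal cycloaddition. On step economy the two are expected to be close, with the chosen plan slightly shorter.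

Key step: step 8

Remarks on the chemistry (assumptions):
- The diene 14 must carry its silyloxymethyl group on C4 of the hexa-3,5-dien-1-yne chain (the internal diene carbon next to the alkynyl-bearing terminus), with a 3Z double bond. A 3-substituted chain would put the oxymethyl carbon and the alkyne on the same ring atom and cannot give ring A.
- 15 and 16 are racemic; 15 is expected as a mixture of C7 epimers and 16 may contain double-bond isomers, all of which converge on 17.
- The protection of 1 must stop at the 4-O-monoether, because the 2-hydroxyl closes the lactone in step 2.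

## Route

Step 1
Reactants: 1 2,4-dihydroxybenzaldehyde
Product: 2 2-hydroxy-4-(methoxymethoxy)benzaldehyde
Conditions: MOMCl (1.05 equiv), K2CO3, acetone, 0 °C → rt
Reagents that add atoms: chloromethyl methyl ether, COCCl
Why: Williamson-type O-alkylation; the 2-hydroxyl is hydrogen-bonded to the aldehyde and is less acidic and less nucleophilic, so one equivalent of the chloride with a weak base should alkylate only the 4-hydroxyl.

Step 2
Reactants: 2 2-hydroxy-4-(methoxymethoxy)benzaldehyde; 3 ethyl nitroacetate
Product: 5 7-(methoxymethoxy)-3-nitro-2H-chromen-2-one, via Knoevenagel nitroacrylate 4 (not isolated)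
Conditions: piperidine (cat.), AcOH (cat.), toluene, reflux, Dean–Stark
Reagents that add atoms: none
Why: Knoevenagel condensation of the acidic nitroacetate with the aldehyde, then lactonisation of the (E)-nitroacrylate 4 (aryl cis to the ester) onto the free 2-hydroxyl with loss of ethanol; this is the standard entry to 3-nitrocoumarins and the buffered medium should leave the acetal intact.

Step 3
Reactants: 6 4-iodophenol
Product: 7 1-iodo-4-(methoxymethoxy)benzene
Conditions: MOMCl, iPr2NEt, CH2Cl2, 0 °C → rt
Reagents that add atoms: chloromethyl methyl ether, COCCl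
Why: O-alkylation of a phenol with an α-chloro ether under amine base; 7 serves both as precursor of the arylacetylene and of the aryllithium.

Step 4
Reactants: 7 1-iodo-4-(methoxymethoxy)benzene
Product: 9 1-ethynyl-4-(methoxymethoxy)benzene, via arylethynyl trimethylsilane 8 (not isolated)
Conditions: HC≡CSiMe3 (1.2 equiv), PdCl2(PPh3)2 (2 mol %), CuI (4 mol %), Et3N, THF, rt; then K2CO3, MeOH, rt
Reagents that add atoms: ethynyl(trimethyl)silane, C#C[Si](C)(C)C
Why: Sonogashira coupling of an aryl iodide (zerovalent palladium formed in situ, copper acetylide as transfer agent), followed by base-catalysed methanolysis of the C–Si bond once the iodide is consumed.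

Step 5
Reactants: 10 prop-2-yn-1-ol
Product: 12 (2Z)-2-(iodomethylidene)but-3-en-1-ol, via cyclic alkenylmagnesium alkoxide 11 (not isolated)
Conditions: CH2=CHMgBr (3 equiv), CuI (10 mol %), THF, 0 °C → rt; then I2, THF, −78 → 0 °C; aq. NH4Cl, Na2S2O3
Reagents that add atoms: vinylmagnesium bromide, C=C[Mg]Br; iodine, II
Why: Copper-catalysed anti-carbomagnesiation of a propargylic alcohol: the vinyl group adds to the carbon bearing the CH2O arm and magnesium to the terminal carbon, where the alkoxide holds it in a five-membered chelate. Iodinolysis of the C–Mg bond with retention then places iodine cis to CH2OH and trans to the vinyl group.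

Step 6
Reactants: 12 (2Z)-2-(iodomethylidene)but-3-en-1-ol
Product: 13 tert-butyl{[(2Z)-2-(iodomethylidene)but-3-en-1-yl]oxy}dimethylsilane
Conditions: TBSCl, imidazole, CH2Cl2, 0 °C → rt
Reagents that add atoms: tert-butyl(chloro)dimethylsilane, CC(C)(C)[Si](C)(C)Cl
Why: Standard silylation of a primary allylic alcohol; the silyl ether shields the alcohol from DDQ and from the organolithium later and falls off in the final acid step.

Step 7
Reactants: 13 tert-butyl{[(2Z)-2-(iodomethylidene)but-3-en-1-yl]oxy}dimethylsilane; 9 1-ethynyl-4-(methoxymethoxy)benzene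
Product: 14 (3Z)-4-({[tert-butyl(dimethyl)silyl]oxy}methyl)-1-[4-(methoxymethoxy)phenyl]hexa-3,5-dien-1-yne
Conditions: PdCl2(PPh3)2 (3 mol %), CuI (5 mol %), Et3N, THF, rt, degassed, dark
Reagents that add atoms: none
Why: Sonogashira coupling of an alkenyl iodide, which reacts at room temperature with retention of the double-bond geometry, so the alkynyl group ends up trans to the vinyl group (the outside position of the diene).

Step 8
Reactants: 5 7-(methoxymethoxy)-3-nitro-2H-chromen-2-one; 14 (3Z)-4-({[tert-butyl(dimethyl)silyl]oxy}methyl)-1-[4-(methoxymethoxy)phenyl]hexa-3,5-dien-1-yne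
Product: 15 rac-(6aR,10aR)-8-({[tert-butyl(dimethyl)silyl]oxy}methyl)-3-(methoxymethoxy)-7-{[4-(methoxymethoxy)phenyl]ethynyl}-6a-nitro-6a,7,10,10a-tetrahydro-6H-benzo[c]chromen-6-one (cis ring fusion; C7 epimers)
Conditions: 14 (2 equiv), BHT (cat.), toluene (1 M), 110 °C, sealed tube, Ar
Reagents that add atoms: none
Why: Thermal normal-electron-demand Diels–Alder reaction, concerted but asynchronous: the HOMO of s-cis 14 has its largest coefficient at the unsubstituted CH2 terminus because of the conjugating alkynyl group at the other end, and the LUMO of the nitro- and carbonyl-activated C3=C4 bond of 5 has its largest coefficient at C4. The bond from the CH2 terminus to C4 of 5 (ring A C3–C2) is therefore the more advanced one, and the bond from the alkynyl-bearing terminus to the nitro-bearing carbon (ring A C6–C1) follows in the same transition state. The closest known reaction type is the cycloaddition of 3-nitrocoumarins with 1,3-dienes to 6a-nitro-tetrahydrobenzo[c]chromen-6-ones. One ring, ring A, is closed as a cyclohexene by intermolecular suprafacial [4+2] addition on both partners. The two ring-fusion centres C6a and C10a come out cis (nitro and hydrogen on the same face) because the dienophile geometry is locked in the lactone and is transferred suprafacially. The third centre, C7, depends on endo or exo approach and is left uncontrolled, since it becomes sp2 in the next two steps; 15 is racemic. The step needs the ortho orientation and reaction at the diene and not at the enyne or through the nitroalkene as a heterodiene: the matched polarisation outweighs the weak opposing effect of the 2-silyloxymethyl group, and the slim alkynyl group in the outside position keeps the s-cis conformer accessible. High concentration and a radical inhibitor should favour cycloaddition over oligomerisation of 14.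

Step 9
Reactants: 15 rac-(6aR,10aR)-8-({[tert-butyl(dimethyl)silyl]oxy}methyl)-3-(methoxymethoxy)-7-{[4-(methoxymethoxy)phenyl]ethynyl}-6a-nitro-6a,7,10,10a-tetrahydro-6H-benzo[c]chromen-6-one
Product: 16 8-({[tert-butyl(dimethyl)silyl]oxy}methyl)-3-(methoxymethoxy)-7-{[4-(methoxymethoxy)phenyl]ethynyl}-10,10a-dihydro-6H-benzo[c]chromen-6-one (racemic)
Conditions: DBU (1.5 equiv), CH2Cl2, 0 °C, short contact; aq. NH4Cl
Reagents that add atoms: none
Why: Base-induced β-elimination of nitrous acid from a tertiary α-nitro lactone: DBU removes the acidic allylic and propargylic C7–H and nitrite leaves from C6a, as known for Diels–Alder adducts of nitroalkenes; low temperature and a short contact time limit further base-mediated isomerisation.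

Step 10
Reactants: 16 8-({[tert-butyl(dimethyl)silyl]oxy}methyl)-3-(methoxymethoxy)-7-{[4-(methoxymethoxy)phenyl]ethynyl}-10,10a-dihydro-6H-benzo[c]chromen-6-one
Product: 17 8-({[tert-butyl(dimethyl)silyl]oxy}methyl)-3-(methoxymethoxy)-7-{[4-(methoxymethoxy)phenyl]ethynyl}-6H-benzo[c]chromen-6-one
Conditions: DDQ (1.2 equiv), toluene, rt → 50 °C
Reagents that add atoms: none
Why: DDQ dehydrogenation: hydride abstraction from the benzylic and allylic C10a–H gives a cyclohexadienyl cation that loses a proton to the arene; aromatisation drives the step and acetals, silyl ether and alkyne are inert to the quinone.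

Step 11
Reactants: 17 8-({[tert-butyl(dimethyl)silyl]oxy}methyl)-3-(methoxymethoxy)-7-{[4-(methoxymethoxy)phenyl]ethynyl}-6H-benzo[c]chromen-6-one; 7 1-iodo-4-(methoxymethoxy)benzene
Product: 20 {4-({[tert-butyl(dimethyl)silyl]oxy}methyl)-2'-hydroxy-4'-(methoxymethoxy)-3-{[4-(methoxymethoxy)phenyl]ethynyl}[1,1'-biphenyl]-2-yl}bis[4-(methoxymethoxy)phenyl]methanol, via aryllithium 18 (not isolated), via ring-opened ketone lithium phenoxide 19 (not isolated)
Conditions: 7 (3.3 equiv), t-BuLi (6.6 equiv), THF, −78 °C; then 17, −78 → 0 °C; aq. NH4Cl
Reagents that add atoms: none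
Why: Iodine–lithium exchange gives 18; its first 1,2-addition to the aryl lactone expels the aryloxide and gives ketone 19, and a second addition gives the tertiary alkoxide, the known double addition of organolithiums to aryl esters and benzo[c]chromen-6-ones. The excess reagent compensates for the hindrance at C7.

Step 12
Reactants: 20 {4-({[tert-butyl(dimethyl)silyl]oxy}methyl)-2'-hydroxy-4'-(methoxymethoxy)-3-{[4-(methoxymethoxy)phenyl]ethynyl}[1,1'-biphenyl]-2-yl}bis[4-(methoxymethoxy)phenyl]methanol
Product: 22 selaginellin F (4-[{2',4'-dihydroxy-4-(hydroxymethyl)-3-[(4-hydroxyphenyl)ethynyl][1,1'-biphenyl]-2-yl}(4-hydroxyphenyl)methylidene]cyclohexa-2,5-dien-1-one), via deprotected triaryl carbinol 21 (not isolated)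
Conditions: conc. aq. HCl, MeOH/THF (1:1), 45 °C; then aq. NaHCO3 to pH 6–7
Reagents that add atoms: none
Why: Acid-catalysed acetal exchange removes the four methoxymethyl groups (methanol takes up the formaldehyde unit as dimethoxymethane, away from the resorcinol) and cleaves the silyl ether. The bis(4-hydroxyphenyl) carbinol then ionises and loses a phenolic proton on neutralisation to give the para-quinone methide, as in fuchsone formation from 4-hydroxytrityl alcohols; no stereocentre is involved.

## Compound list

1 | 2,4-dihydroxybenzaldehyde | O=Cc1ccc(O)cc1O | starting material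
2 | 2-hydroxy-4-(methoxymethoxy)benzaldehyde | O=Cc1ccc(OCOC)cc1O | intermediate
3 | ethyl nitroacetate | CCOC(=O)C[N+](=O)[O-] | starting material
4 | ethyl (2E)-3-[2-hydroxy-4-(methoxymethoxy)phenyl]-2-nitroprop-2-enoate | CCOC(=O)/C(=C\c1ccc(OCOC)cc1O)[N+](=O)[O-] | intermediate (not isolated)
5 | 7-(methoxymethoxy)-3-nitro-2H-chromen-2-one | COCOc1ccc2cc([N+](=O)[O-])c(=O)oc2c1 | intermediate
6 | 4-iodophenol | Oc1ccc(I)cc1 | starting material
7 | 1-iodo-4-(methoxymethoxy)benzene | COCOc1ccc(I)cc1 | intermediate
8 | {[4-(methoxymethoxy)phenyl]ethynyl}(trimethyl)silane | COCOc1ccc(C#C[Si](C)(C)C)cc1 | intermediate (not isolated)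
9 | 1-ethynyl-4-(methoxymethoxy)benzene | COCOc1ccc(C#C)cc1 | intermediate
10 | prop-2-yn-1-ol | C#CCO | starting material
11 | 4-ethenyl-2,5-dihydro-1,2-oxamagnesole (chelated alkenylmagnesium alkoxide, magnesium cis to the CH2O arm) | C=CC1=C[Mg]OC1 | intermediate (not isolated)
12 | (2Z)-2-(iodomethylidene)but-3-en-1-ol | C=C/C(CO)=C/I | intermediate
13 | tert-butyl{[(2Z)-2-(iodomethylidene)but-3-en-1-yl]oxy}dimethylsilane | C=C/C(CO[Si](C)(C)C(C)(C)C)=C/I | intermediate
14 | (3Z)-4-({[tert-butyl(dimethyl)silyl]oxy}methyl)-1-[4-(methoxymethoxy)phenyl]hexa-3,5-dien-1-yne | C=C/C(CO[Si](C)(C)C(C)(C)C)=C/C#Cc1ccc(OCOC)cc1 | intermediate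
15 | rac-(6aR,10aR)-8-({[tert-butyl(dimethyl)silyl]oxy}methyl)-3-(methoxymethoxy)-7-{[4-(methoxymethoxy)phenyl]ethynyl}-6a-nitro-6a,7,10,10a-tetrahydro-6H-benzo[c]chromen-6-one (racemic, one enantiomer drawn, C7 undefined) | O=C1Oc2cc(OCOC)ccc2[C@H]2CC=C(CO[Si](C)(C)C(C)(C)C)C(C#Cc3ccc(OCOC)cc3)[C@@]12[N+](=O)[O-] | intermediate
16 | 8-({[tert-butyl(dimethyl)silyl]oxy}methyl)-3-(methoxymethoxy)-7-{[4-(methoxymethoxy)phenyl]ethynyl}-10,10a-dihydro-6H-benzo[c]chromen-6-one (racemic at C10a) | O=C1Oc2cc(OCOC)ccc2C2CC=C(CO[Si](C)(C)C(C)(C)C)C(C#Cc3ccc(OCOC)cc3)=C12 | intermediate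
17 | 8-({[tert-butyl(dimethyl)silyl]oxy}methyl)-3-(methoxymethoxy)-7-{[4-(methoxymethoxy)phenyl]ethynyl}-6H-benzo[c]chromen-6-one | O=C1Oc2cc(OCOC)ccc2-c2ccc(CO[Si](C)(C)C(C)(C)C)c(C#Cc3ccc(OCOC)cc3)c12 | intermediate
18 | [4-(methoxymethoxy)phenyl]lithium | [Li]c1ccc(OCOC)cc1 | intermediate (not isolated)
19 | lithium 2-[4-({[tert-butyl(dimethyl)silyl]oxy}methyl)-2-[4-(methoxymethoxy)benzoyl]-3-{[4-(methoxymethoxy)phenyl]ethynyl}phenyl]-5-(methoxymethoxy)phenolate | [Li]Oc1cc(OCOC)ccc1-c1ccc(CO[Si](C)(C)C(C)(C)C)c(C#Cc2ccc(OCOC)cc2)c1C(=O)c1ccc(OCOC)cc1 | intermediate (not isolated)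
20 | {4-({[tert-butyl(dimethyl)silyl]oxy}methyl)-2'-hydroxy-4'-(methoxymethoxy)-3-{[4-(methoxymethoxy)phenyl]ethynyl}[1,1'-biphenyl]-2-yl}bis[4-(methoxymethoxy)phenyl]methanol | OC(c1ccc(OCOC)cc1)(c1ccc(OCOC)cc1)c1c(-c2ccc(OCOC)cc2O)ccc(CO[Si](C)(C)C(C)(C)C)c1C#Cc1ccc(OCOC)cc1 | intermediate
21 | 2'-[hydroxybis(4-hydroxyphenyl)methyl]-4'-(hydroxymethyl)-3'-[(4-hydroxyphenyl)ethynyl][1,1'-biphenyl]-2,4-diol | OC(c1ccc(O)cc1)(c1ccc(O)cc1)c1c(-c2ccc(O)cc2O)ccc(CO)c1C#Cc1ccc(O)cc1 | intermediate (not isolated)
22 | selaginellin F, 4-[{2',4'-dihydroxy-4-(hydroxymethyl)-3-[(4-hydroxyphenyl)ethynyl][1,1'-biphenyl]-2-yl}(4-hydroxyphenyl)methylidene]cyclohexa-2,5-dien-1-one (no stereocentre) | O=C1C=CC(=C(c2ccc(O)cc2)c2c(-c3ccc(O)cc3O)ccc(CO)c2C#Cc2ccc(O)cc2)C=C1 | target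

## Step count and least certain steps

Total: 12 steps. Longest linear sequence: 8 steps (10 → 12 → 13 → 14 → 15 → 16 → 17 → 20 → 22; the branch from 6 through 7 and 9 is equally long).

Step 8 (key step). The most likely failure is a sluggish cycloaddition: the 7-alkoxy group lowers the electrophilicity of 5, and 14 is a 1,2-disubstituted diene of only moderate electron density, so oligomerisation of the diene or thermal loss of HNO2 from the first-formed adduct may compete. A second risk is erosion of the orientation by the 2-substituent. Fallback, setting out from 13 and 5 and returning at 17: the diene terminus is given an oxygen substituent, which raises the HOMO and enforces the same orientation, and the alkyne is brought in afterwards.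
- CuI with 3,4,7,8-tetramethyl-1,10-phenanthroline, Cs2CO3 and benzyl alcohol in toluene at 80 °C would convert 13 with retention into the benzyl dienyl ether F1.
- F1 should add to 5 well below 80 °C to give the cis-fused 7-benzyloxy nitro adduct F2.
- DBU would give the dihydro lactone F3 and DDQ the 7-benzyloxy benzo[c]chromenone F4.
- Hydrogenolysis (H2, Pd/C, EtOAc; no alkyne is present yet) would free the phenol F5, and Tf2O with pyridine would give the aryl triflate F6.
- Sonogashira coupling of F6 with 9 (PdCl2(PPh3)2, CuI, Et3N, DMF, 60 °C) would deliver 17.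

Step 9. The base that removes HNO2 can also move the acidic propargylic proton of the dihydroarene, so propargyl–allenyl isomerisation followed by a redox-neutral aromatisation to a styryl side chain may destroy the alkyne. The elimination may also stall for the C7 epimer that has no anti hydrogen. Fallback, setting out from 15 and returning at 17: radical denitration without base (Bu3SnH, AIBN, toluene, 80 °C) would give the nitro-free tetrahydro lactone F7 as a mixture of stereoisomers. A double dehydrogenation of F7 with DDQ (2.5 equiv, dioxane, reflux) would then lead to 17.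

Step 11. The second addition may stop at the hindered 2,6-disubstituted ketone 19, whose neighbouring lithium phenoxide adds to the shielding. On warming, the tertiary alkoxide may also add to the ortho alkyne. Fallback, setting out from 17 and returning at 21 (inside step 12, and so at 22): the two additions are separated.
- One equivalent of 18 at −78 °C with cold quench should give the hydroxy ketone F8.
- MOMCl and iPr2NEt would cap its phenol as the methoxymethyl ether F9.
- The less basic and more oxophilic arylcerium reagent made from 18 and CeCl3 (THF, −78 → 0 °C) should add to F9 to give the fully protected carbinol F10, which enters the conditions of step 12.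

Step 12. The triaryl cation formed in acid may be captured by the 2'-hydroxyl of ring B, closing a six-membered cyclic trityl ether instead of losing a proton to the quinone methide. Formaldehyde equivalents from the acetals may also alkylate the free resorcinol, and the electron-rich alkyne may be hydrated if the acid is too strong. Fallback, setting out from 20 and returning at 22: if ring closure prevails, the cyclic ether F11 (the 6,6-bis(4-hydroxyphenyl)-6H-benzo[c]chromene) is accepted as the product of the acid step. F11 would then be opened with dilute aqueous NaOH in THF at 0 °C, where a 4-phenoxide expels the ring B aryloxide in a 1,6-elimination, as in the opening of phenolphthalein-type lactones. Cold neutralisation with pH 7 phosphate buffer would give 22.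

## Further compounds

F1 | step 8 | tert-butyl{[(2Z)-2-[(benzyloxy)methylidene]but-3-en-1-yl]oxy}dimethylsilane | C=C/C(CO[Si](C)(C)C(C)(C)C)=C/OCc1ccccc1
F2 | step 8 | rac-(6aR,10aR)-7-(benzyloxy)-8-({[tert-butyl(dimethyl)silyl]oxy}methyl)-3-(methoxymethoxy)-6a-nitro-6a,7,10,10a-tetrahydro-6H-benzo[c]chromen-6-one (C7 undefined) | O=C1Oc2cc(OCOC)ccc2[C@H]2CC=C(CO[Si](C)(C)C(C)(C)C)C(OCc3ccccc3)[C@@]12[N+](=O)[O-]
F3 | step 8 | 7-(benzyloxy)-8-({[tert-butyl(dimethyl)silyl]oxy}methyl)-3-(methoxymethoxy)-10,10a-dihydro-6H-benzo[c]chromen-6-one (racemic) | O=C1Oc2cc(OCOC)ccc2C2CC=C(CO[Si](C)(C)C(C)(C)C)C(OCc3ccccc3)=C12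
F4 | step 8 | 7-(benzyloxy)-8-({[tert-butyl(dimethyl)silyl]oxy}methyl)-3-(methoxymethoxy)-6H-benzo[c]chromen-6-one | O=C1Oc2cc(OCOC)ccc2-c2ccc(CO[Si](C)(C)C(C)(C)C)c(OCc3ccccc3)c12
F5 | step 8 | 8-({[tert-butyl(dimethyl)silyl]oxy}methyl)-7-hydroxy-3-(methoxymethoxy)-6H-benzo[c]chromen-6-one | O=C1Oc2cc(OCOC)ccc2-c2ccc(CO[Si](C)(C)C(C)(C)C)c(O)c12
F6 | step 8 | 8-({[tert-butyl(dimethyl)silyl]oxy}methyl)-3-(methoxymethoxy)-6-oxo-6H-benzo[c]chromen-7-yl trifluoromethanesulfonate | O=C1Oc2cc(OCOC)ccc2-c2ccc(CO[Si](C)(C)C(C)(C)C)c(OS(=O)(=O)C(F)(F)F)c12
F7 | step 9 | 8-({[tert-butyl(dimethyl)silyl]oxy}methyl)-3-(methoxymethoxy)-7-{[4-(methoxymethoxy)phenyl]ethynyl}-6a,7,10,10a-tetrahydro-6H-benzo[c]chromen-6-one (mixture of stereoisomers) | O=C1Oc2cc(OCOC)ccc2C2CC=C(CO[Si](C)(C)C(C)(C)C)C(C#Cc3ccc(OCOC)cc3)C12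
F8 | step 11 | {4-({[tert-butyl(dimethyl)silyl]oxy}methyl)-2'-hydroxy-4'-(methoxymethoxy)-3-{[4-(methoxymethoxy)phenyl]ethynyl}[1,1'-biphenyl]-2-yl}[4-(methoxymethoxy)phenyl]methanone | Oc1cc(OCOC)ccc1-c1ccc(CO[Si](C)(C)C(C)(C)C)c(C#Cc2ccc(OCOC)cc2)c1C(=O)c1ccc(OCOC)cc1
F9 | step 11 | {4-({[tert-butyl(dimethyl)silyl]oxy}methyl)-2',4'-bis(methoxymethoxy)-3-{[4-(methoxymethoxy)phenyl]ethynyl}[1,1'-biphenyl]-2-yl}[4-(methoxymethoxy)phenyl]methanone | COCOc1cc(OCOC)ccc1-c1ccc(CO[Si](C)(C)C(C)(C)C)c(C#Cc2ccc(OCOC)cc2)c1C(=O)c1ccc(OCOC)cc1
F10 | step 11 | {4-({[tert-butyl(dimethyl)silyl]oxy}methyl)-2',4'-bis(methoxymethoxy)-3-{[4-(methoxymethoxy)phenyl]ethynyl}[1,1'-biphenyl]-2-yl}bis[4-(methoxymethoxy)phenyl]methanol | OC(c1ccc(OCOC)cc1)(c1ccc(OCOC)cc1)c1c(-c2ccc(OCOC)cc2OCOC)ccc(CO[Si](C)(C)C(C)(C)C)c1C#Cc1ccc(OCOC)cc1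
F11 | step 12 | 8-(hydroxymethyl)-6,6-bis(4-hydroxyphenyl)-7-[(4-hydroxyphenyl)ethynyl]-6H-benzo[c]chromen-3-ol | Oc1ccc(cc1)C1(c2ccc(O)cc2)Oc2cc(O)ccc2-c2ccc(CO)c(C#Cc3ccc(O)cc3)c12
A1 | alternative 1 | 6-[(methoxymethoxy)methyl]-3-(prop-2-en-1-yloxy)-2-(trimethylsilyl)phenyl trifluoromethanesulfonate | C=CCOc1ccc(COCOC)c(OS(=O)(=O)C(F)(F)F)c1[Si](C)(C)C
A2 | alternative 1 | 1,3-bis[4-(methoxymethoxy)phenyl]propane-1,3-dione | COCOc1ccc(cc1)C(=O)CC(=O)c1ccc(OCOC)cc1
A3 | alternative 1 | 2-{2-[4-(methoxymethoxy)benzoyl]-6-[(methoxymethoxy)methyl]-3-(prop-2-en-1-yloxy)phenyl}-1-[4-(methoxymethoxy)phenyl]ethan-1-one | C=CCOc1ccc(COCOC)c(CC(=O)c2ccc(OCOC)cc2)c1C(=O)c1ccc(OCOC)cc1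
A4 | alternative 2 | 2-ethynyl-5-(methoxymethoxy)phenyl prop-2-yn-1-yl but-2-ynedioate | C#CCOC(=O)C#CC(=O)Oc1cc(OCOC)ccc1C#C
A5 | alternative 2 | 3-(methoxymethoxy)-6H-benzo[c]chromen-6-one with a γ-lactone fused across C7–C8 (carbonyl on C7, OCH2 on C8) | COCOc1ccc2c(c1)OC(=O)c1c-2ccc2c1C(=O)OC2
A6 | alternative 3 | 3-formyl-2',4'-bis(methoxymethoxy)-4-[(methoxymethoxy)methyl][1,1'-biphenyl]-2-yl trifluoromethanesulfonate | COCOCc1ccc(-c2ccc(OCOC)cc2OCOC)c(OS(=O)(=O)C(F)(F)F)c1C=O
A7 | alternative 3 | 1,2-bis[4-(methoxymethoxy)phenyl]ethyne | COCOc1ccc(cc1)C#Cc1ccc(OCOC)cc1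
A8 | alternative 3 | 4-[2,4-bis(methoxymethoxy)phenyl]-7-[(methoxymethoxy)methyl]-2,3-bis[4-(methoxymethoxy)phenyl]-1H-inden-1-one | COCOCc1ccc(-c2ccc(OCOC)cc2OCOC)c2c1C(=O)C(c1ccc(OCOC)cc1)=C2c1ccc(OCOC)cc1
A9 | alternative 3 | 2,3-epoxide of A8 (racemic 2,3-epoxy-2,3-dihydro-1H-inden-1-one) | COCOCc1ccc(-c2ccc(OCOC)cc2OCOC)c2c1C(=O)C1(c3ccc(OCOC)cc3)OC21c1ccc(OCOC)cc1
A10 | alternative 3 | {2',4'-bis(methoxymethoxy)-4-[(methoxymethoxy)methyl]-3-{[4-(methoxymethoxy)phenyl]ethynyl}[1,1'-biphenyl]-2-yl}[4-(methoxymethoxy)phenyl]methanone | COCOCc1ccc(-c2ccc(OCOC)cc2OCOC)c(C(=O)c2ccc(OCOC)cc2)c1C#Cc1ccc(OCOC)cc1
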